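(Readings and results are calculated from invented constants; the scatter is artificial.)

Your vessel is closed, stirred and isothermal. Starting material (A) meets reagent (B) in the suspected step to intermediate, which goes on to target or side product, while B can also pair to homo dimer.

all flasks: starting material 0.050 M

| flask | reagent | remark | time |
|---|---|---|---|
| red | 0.075 M | the very flask that is asked about, followed so far |  |
| blue | 0.15 M | run made earlier |  |
| flask | 0.0750 M |  | 20 h |

- red (time / h: target / %, starting material / %): 3.00: 62.1, 22.5; 6.00: 69.9, 14.1; 8.00: 72.0, 10.6; 12.0: 74.2, 9.9; 15.0: 75.1, 10.0; 20.0: 73.1, 8.5
- blue (time / min: target / %, starting material / %): 10.0: 15.2, 49.7; 15.0: 23.9, 44.5; 20.0: 29.5, 43.0; 30.0: 39.3, 34.9; 50.0: 53.1, 29.2; 80.0: 61.3, 19.1; 120: 68.7, 15.0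

(readings scatter by 1 percentage point)

- north-west: change nothing and wait 10 h more
- north: at 20 h take out 90% of the target then present, then wait 10 h
- west: at 20 h add starting material, 50.0% of the amount charged, then wait 10 h
- east: at 20 h add reagent, 50.0% of the amount charged, then wait 10 h

- removed target is counted in
- on the list of suspects stand: starting material + reagent <-> intermediate; intermediate -> target; intermediate -> side product; 2 reagent -> homo dimer
- additions bring no volume worth counting

1. target, in percent of the starting material first charged, at 20 h
2. the option that brings most further target ("none" if no option brings more than 2 percentage points) (north-west / north / west / east / none)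
3. target present, with what was taken out counted in, in percent of the starting material first charged, after north-west
4. target present, with what was taken out counted in, in percent of the starting material first charged, after north

The red run stalls with a mean of 9.47% A over its readings from 12.0 h to 20.0 h, yet blue, with twice the reagent, is still falling from 19.1% to 15.0%. I therefore treat B as the limiting reagent. That plateau mean puts the uptake of B by A near 0.0453 M of the 0.075 M charged, and as an estimate I book the difference, 0.0297 M, to homo dimer.

The path to intermediate is first order in B and the path to homo dimer second order, so I take their split to go as [A]/[B]. Hence Q = 2.28, the competition number: B reaching A per B lost to homo dimer, multiplied by [B]/[A].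

For east, Q gives A 0.00839 M of the added B, more than the 0.00473 M of A left. One number is not enough, though: target also needs the selectivity f, the target formed per A converted, which is 0.819 in red and 0.808 in blue. East can then bring about 7.8 percentage points. I reckon 74.1% now and about that after north-west, with A in red reading 9.9% at 12.0 h and 8.5% at 20.0 h. No suspect step starts from target, so I expect north to give the same count as north-west.

The forecast says 74.3% now, 74.6% after north-west, 74.6% after north and east as best, with “Waiting gives almost nothing”, its figure for now lying slightly above mine.

The flask gives 74.7%, 75.5% after north-west and 75.5% after north. East brings 6.1 points and west 1.4 points, so the best option is east.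

    starting material + reagent ⇌ intermediate (K = 7.20 M⁻¹, k = 97.0 M⁻¹ h⁻¹)
    intermediate → target (k = 3.10 h⁻¹)
    intermediate → side product (k = 0.720 h⁻¹)
    2 reagent → homo dimer (k = 5.20 M⁻¹ h⁻¹)

The flask has nearly come to rest at 20 h, with 7.92% of its A and 1.17% of its B free. Q at these amounts gives a split of 10.3, so A should still lose 1.6 points. Computed to 200 h, A falls by 1.7 points and target reaches 76.1%.

In the neighbour flask with 0.030 M reagent, Q gives a split of 3.81, hence 47.5% of A converted, 52.5% left and 38.9% target. The computed flask holds 48.2% A and 42.0% target.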